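The runs were generated by integration from invented constants; scatter was added.

1. The constant to read first is the half-life of the substrate. In Tuesday's run it falls from 65.3 % at 0.250 d to 17.1 % at 1.04 d, so the half-life reads 0.409 d, with the scatter of those readings.

2. That pace holds in the pairs of runs compared here. At 0.417 d, Monday's run has 49.8 % left and Tuesday's 48.9 %, despite different first nucleophile. At 0.500 d, Friday's 42.5 % stands beside Thursday's 42.2 %, despite different substrate and first nucleophile. This looks like a slow first step, the rate-limiting step.

3. Now divide the feed time by this half-life. This feed count, 9.79, is your clock for a slow addition.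

| setting | Tuesday's | Thursday's | Monday's | Friday's | zeta | beta | epsilon |
|---|---|---|---|---|---|---|---|
| substrate | 48 mM | 48 mM | 48 mM | 72 mM | 48 mM | 48 mM | 48 mM |
| first nucleophile | 33.6 mM | 23 mM | 50 mM | 33.6 mM | 33.6 mM | 33.6 mM (fed, over 4.0 d) | 33.6 mM |
| second nucleophile | 57.6 mM | 57.6 mM | 57.6 mM | 57.6 mM | 57.6 mM (fed, over 4.0 d) | 57.6 mM | 57.6 mM |
| remark | run made earlier | run made earlier | run made earlier | run made earlier | all else is in the flask from the start; the feed brings no volume worth counting | all else is in the flask from the start; the feed brings no volume worth counting | everything together at the start |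
| time |  |  |  |  | 5.0 d | 5.0 d | 5.0 d |

| run | time / d | target / % | other capture product / % | substrate / % |
|---|---|---|---|---|
| Tuesday's | 0.250 | 24.6 | 1.9 | 65.3 |
| Tuesday's | 0.417 | 35.1 | 1.8 | 48.9 |
| Tuesday's | 0.625 | 45.7 | 4.5 | 33.2 |
| Tuesday's | 1.04 | 54.3 | 5.3 | 17.1 |
| Tuesday's | 1.67 | 58.0 | 5.6 | 6.3 |
| Tuesday's | 3.00 | 59.8 | 5.6 | 1.2 |
| Thursday's | 0.500 | 32.3 | 3.8 | 42.2 |
| Thursday's | 0.833 | 39.2 | 5.2 | 24.6 |
| Thursday's | 1.25 | 41.6 | 7.8 | 12.0 |
| Thursday's | 2.00 | 42.0 | 9.1 | 4.2 |
| Thursday's | 4.00 | 44.1 | 8.2 | 0.5 |
| Thursday's | 6.00 | 43.6 | 8.8 | 0 |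
| Monday's | 0.417 | 41.2 | 2.2 | 49.8 |
| Monday's | 1.25 | 69.4 | 4.3 | 12.5 |
| Monday's | 2.00 | 75.9 | 3.6 | 4.0 |
| Monday's | 3.00 | 77.6 | 4.5 | 0.8 |
| Monday's | 5.00 | 78.0 | 4.2 | 1.3 |
| Monday's | 6.00 | 77.8 | 3.9 | 0 |
| Friday's | 0.500 | 35.2 | 3.8 | 42.5 |
| Friday's | 1.67 | 41.6 | 7.5 | 4.6 |
| Friday's | 3.00 | 43.6 | 7.4 | 0.5 |
| Friday's | 4.00 | 44.2 | 8.1 | 0 |
| Friday's | 6.00 | 42.6 | 7.2 | 0 |

(standard deviation of a reading: 0.5 percentage points)

- the analysis behind the earlier runs scatters by 0.5 percentage points, standard deviation

- the flask with the highest share of target in target plus other capture product ("all alike" if they lie within 1.5 percentage points) (zeta / beta / epsilon / all alike)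
- share of target in target plus other capture product at the end, zeta
- share of target in target plus other capture product at the end, beta
- share of target in target plus other capture product at the end, epsilon

4. First instants: epsilon, which repeats Tuesday's charges, has both nucleophiles in full. In zeta and beta, the feed has delivered 10.2 % of the fed nucleophile's charge after one half-life; what stands in the flask is less, as far as any of it has already reacted.

5. Middle: after 3 half-lives, at 1.23 d, 87.5 % of the substrate has gone, but the feed has delivered 30.6 %, so the substrate runs ahead of the feed.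

6. What lagging costs: at the last readings, the unseen part is 18.3 % in Monday's run and 47.6 % in Thursday's, which has less first nucleophile. Thursday's share of target is also lower than Tuesday's: 83.2 % against 91.4 %.

7. End: after the full count, 0.113 % of the substrate remains, so the last of the feed meets hardly any.

8. My reckoning: epsilon stays near Tuesday's share, zeta stands above it, and beta falls below Thursday's.

The forecast gave 97.7 % for zeta, 70 % for beta and 91.4 % for epsilon, holding that “the first nucleophile is starved early” in beta.

    substrate → intermediate (k = 0.0710 h⁻¹)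
    first nucleophile + intermediate → target (k = 40.0 M⁻¹ h⁻¹)
    second nucleophile + intermediate → other capture product (k = 1.50 M⁻¹ h⁻¹)
    second nucleophile → decomposed reagent (k = 0.0590 h⁻¹)
    intermediate → side product (k = 0.150 h⁻¹)
    first nucleophile ⇌ dormant form (K = 1.10, k = 0.0240 h⁻¹)

The flasks give 96.3 % for zeta, 62.8 % for beta and 91.0 % for epsilon, so zeta stands highest. In zeta, the count's 0.113 % of substrate compares with 0.110 % in the flask at 4.00 d, when target stands at 61.6 % and other capture product at 2.35 %. In beta, the half-life gives 57.1 % of the substrate gone by 0.500 d; the step to intermediate has then done 57 % of its turnover up to 5.0 d, with 12.5 % of the first nucleophile fed. Side-product formation reaches its midpoint by 0.590 d, and beta ends with side product at 61.4 %.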